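**Retrosynthetic overview**
1. The ether bridge is the last ring. The C5–O bond forms by a transannular SN2′ "oxygen walk": O‑10 leaves a C3 hemiketal and adds to C5, and a 15‑angelate departs to leave the 4(15)‑methylene.
2. The ten‑membered carbocycle and the γ‑lactone form in one operation. An allylchromium adds to a latent C6 aldehyde to make C6–C7, the bond nature makes when the farnesyl chain closes to a germacrane. O‑6 then lactonises onto C12.
3. The (Z)‑C3‑keto/C6‑enal is hidden in a 2,3‑disubstituted furan. E→Z isomerisation and oxidative spiroketalisation unmask it and tie C3 to O‑10.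
4. In the open chain, C8–C9 comes from a catalytic asymmetric Mukaiyama aldol (sets C8). C10–CH3 comes from a chelate‑controlled Grignard addition (sets C10).
5. Ring order: carbocycle, then γ‑lactone, then 5,10‑ether bridge.

**Assumption:** the target is numbered as a germacran‑12,6‑olide (8‑angelate, 5,10‑ether, 3‑ketone) and is taken to arise in the plant from a 15‑acyloxy 3,10‑hemiketal of the tagitinin F type.

**Step 1**
Reactants: 1 methyl acrylate; 2 2,2-dimethoxyacetaldehyde
Product: 3 methyl 3-hydroxy-4,4-dimethoxy-2-methylidenebutanoate (racemic)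
Conditions: DABCO (20 mol %), dioxane–H2O, rt
Reagents that add atoms: none
Why: Morita–Baylis–Hillman reaction of the acrylate with an activated α,α‑dialkoxy aldehyde; the carbinol centre is left racemic because step 2 erases it.

**Step 2**
Reactants: 3 methyl 3-hydroxy-4,4-dimethoxy-2-methylidenebutanoate
Product: 6 methyl (2Z)-2-(chloromethyl)-4-oxobut-2-enoate, via mesylate 4 (not isolated), via chloro acetal 5 (not isolated)
Conditions: MsCl, Et3N, CH2Cl2, 0 °C → rt; then TFA–H2O (1:1), rt
Reagents that add atoms: methanesulfonyl chloride CS(=O)(=O)Cl; water O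
Why: Mesylation and SN2′ attack of the liberated chloride (allylic transposition of a Baylis–Hillman adduct) give the conjugated alkene with the C8 carbon trans to the ester (Z), and aqueous acid then hydrolyses the acetal without touching the allylic chloride.

**Step 3**
Reactants: 7 furan-3-ylmethanol
Product: 9 3-(hydroxymethyl)furan-2-carbaldehyde, via dilithio furan 8 (not isolated)
Conditions: n-BuLi (2.2 equiv), THF, −78 → 0 °C; DMF, −78 °C → rt; H2O
Reagents that add atoms: N,N-dimethylformamide CN(C)C=O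
Why: Alkoxide‑directed ortho‑lithiation takes place at furan C2 and the dianion is formylated by DMF; no stereocentre is formed.

**Step 4**
Reactants: 9 3-(hydroxymethyl)furan-2-carbaldehyde; 10 1-(triphenyl-λ5-phosphanylidene)propan-2-one
Product: 11 (3E)-4-[3-(hydroxymethyl)furan-2-yl]but-3-en-2-one
Conditions: CH2Cl2, rt
Reagents that add atoms: none
Why: Wittig olefination with a stabilised ylide gives the E‑enone under neutral conditions, so the neighbouring CH2OH does not add to the new enone.

**Step 5**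
Reactants: 11 (3E)-4-[3-(hydroxymethyl)furan-2-yl]but-3-en-2-one
Product: 12 (E)-2-(trimethylsilyloxy)-4-{3-[(trimethylsilyloxy)methyl]furan-2-yl}buta-1,3-diene
Conditions: TMSOTf (2.3 equiv), Et3N (3 equiv), CH2Cl2, 0 °C
Reagents that add atoms: trimethylsilyl trifluoromethanesulfonate C[Si](C)(C)OS(=O)(=O)C(F)(F)F
Why: Soft enolisation/silylation; only the methyl group can enolise, so a single 2‑silyloxydiene forms, and the primary alcohol is masked in the same operation.

**Step 6**
Reactants: 12 (E)-2-(trimethylsilyloxy)-4-{3-[(trimethylsilyloxy)methyl]furan-2-yl}buta-1,3-diene; 6 methyl (2Z)-2-(chloromethyl)-4-oxobut-2-enoate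
Product: 14 methyl (2Z,4R,7E)-2-(chloromethyl)-4-hydroxy-8-[3-(hydroxymethyl)furan-2-yl]-6-oxoocta-2,7-dienoate, via trichlorosilyl aldolate 13 (not isolated)
Conditions: SiCl4 (1.5 equiv), chiral binaphthyldiamine-derived bisphosphoramide (5 mol %), i-Pr2NEt (10 mol %), CH2Cl2, −78 °C; sat. aq NaHCO3; 0.5 M HCl–THF, 0 °C, 10 min
Reagents that add atoms: none
Why: Catalytic enantioselective Mukaiyama aldol addition (Lewis‑base‑activated SiCl4, open transition state, 1,2‑selective for enals); the catalyst antipode is chosen for attack on the Re face of aldehyde 6, which sets C8 as 4R, and the brief acid wash removes both silyl groups.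

**Step 7**
Reactants: 14 methyl (2Z,4R,7E)-2-(chloromethyl)-4-hydroxy-8-[3-(hydroxymethyl)furan-2-yl]-6-oxoocta-2,7-dienoate
Product: 15 methyl (2Z,4R,6S,7E)-2-(chloromethyl)-4,6-dihydroxy-8-[3-(hydroxymethyl)furan-2-yl]-6-methylocta-2,7-dienoate
Conditions: MeMgBr (3.5 equiv, Et2O), CH2Cl2, −78 °C; sat. aq NH4Cl
Reagents that add atoms: methylmagnesium bromide C[Mg]Br
Why: Chelation‑controlled 1,2‑Grignard addition; the C8 magnesium alkoxide and the ketone form a six‑membered half‑chair chelate that is attacked externally along the same trajectory as hydride in a syn‑selective β‑hydroxy‑ketone reduction, which sets C10 (6S, 4,6‑syn), while at −78 °C the hindered conjugated ester and the allylic chloride react more slowly than the activated ketone.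

**Step 8**
Reactants: 15 methyl (2Z,4R,6S,7E)-2-(chloromethyl)-4,6-dihydroxy-8-[3-(hydroxymethyl)furan-2-yl]-6-methylocta-2,7-dienoate
Product: 17 methyl (2Z,4R)-2-(chloromethyl)-4-hydroxy-5-[(2S)-7-hydroxy-9-(hydroxymethyl)-2-methyl-1,6-dioxaspiro[4.4]nona-3,8-dien-2-yl]pent-2-enoate (epimers at spiro C5 and lactol C7), via Z-triol 16 (not isolated)
Conditions: thioxanthen-9-one (10 mol %), MeCN, 405 nm, Ar, rt; then H2O, NaHCO3, NBS (1.05 equiv), 0 °C, dark
Reagents that add atoms: water O
Why: Triplet energy‑transfer E→Z isomerisation excites only the alkenylfuran chromophore, and the twisted Z isomer is no longer sensitised; NBS then brings about an Achmatowicz‑type oxidative spiroketalisation in which O‑10 captures furan C2 (= C3) and water captures C5 (= C6), so C8 and C10 are untouched and the two new acetal centres are labile mixtures that converge in step 9.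

**Step 9**
Reactants: 17 methyl (2Z,4R)-2-(chloromethyl)-4-hydroxy-5-[(2S)-7-hydroxy-9-(hydroxymethyl)-2-methyl-1,6-dioxaspiro[4.4]nona-3,8-dien-2-yl]pent-2-enoate
Product: 20 (3S,4Z,6R,7R,8R,10S)-3,10-epoxy-3,8,15-trihydroxygermacra-1,4,11(13)-trien-12,6-olide, via allylchromium species 18 (not isolated), via macrocyclic hydroxy ester 19 (not isolated)
Conditions: CrCl2 (10 equiv), LiI (20 mol %), DMF, syringe-pump addition (final 2 mM), rt; aq. work-up
Reagents that add atoms: none
Why: Intramolecular Nozaki–Hiyama–Kishi‑type allylation followed by spontaneous lactonisation; Cr(II) inserts only into the allylic C–Cl bond, the lactol delivers the C6 enal while C3 stays masked as the O‑10 hemiketal so that no enedione meets Cr(II), the equilibrating allylchromium reacts through the chair of its E form to give the 6,7‑anti (trans‑lactone) relationship, the C8 carbinol fixes the face of C7 (C8–O inside and bridged to ester/chromium, C9 outside), the bridge fixes C3, and the C6 chromium alkoxide closes onto the methyl ester.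

**Step 10**
Reactants: 20 (3S,4Z,6R,7R,8R,10S)-3,10-epoxy-3,8,15-trihydroxygermacra-1,4,11(13)-trien-12,6-olide; 21 angelic acid [(2Z)-2-methylbut-2-enoic acid]
Product: 24 (5S,6S,7R,8R,10S)-8-angeloyloxy-5,10-epoxy-3-oxogermacra-1,4(15),11(13)-trien-12,6-olide, via mixed anhydride 22 (not isolated), via bis-angelate 23 (not isolated)
Conditions: 21, 2,4,6-Cl3C6H2COCl, Et3N, PhMe, rt; add 20, 75 °C; filter, evaporate; Cs2CO3, MeCN, 0 °C → rt
Reagents that add atoms: none
Why: Proposed new method: DMAP‑free mixed‑anhydride (Yamaguchi‑type) acylation esterifies the primary 15‑OH and the secondary 8‑OH without Z→E leakage while the tertiary hemiketal OH stays free, carbonate then opens the hemiketal to the (1Z,4Z)‑dienone whose C10 alkoxide sits directly over C5 and adds conjugatively, and the C3 enolate expels the 15‑angelate (oxa‑Michael/E1cB = SN2′, irreversible), which creates the 4(15)‑methylene and sets C5 (S) because the one‑atom bridge can only close on the face where O‑10 already lies; the closest known reaction type is the addition–elimination of O‑nucleophiles to 2‑(acyloxymethyl)enones (rearranged Morita–Baylis–Hillman acetates).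

**Compound list**
1 | methyl acrylate | C=CC(=O)OC | starting material
2 | 2,2-dimethoxyacetaldehyde | COC(OC)C=O | starting material
3 | methyl 3-hydroxy-4,4-dimethoxy-2-methylidenebutanoate (racemic) | COC(OC)C(O)C(=C)C(=O)OC | intermediate
4 | methyl 4,4-dimethoxy-3-(methylsulfonyloxy)-2-methylidenebutanoate (racemic, not isolated) | COC(OC)C(OS(C)(=O)=O)C(=C)C(=O)OC | intermediate
5 | methyl (2Z)-2-(chloromethyl)-4,4-dimethoxybut-2-enoate (not isolated) | COC(OC)/C=C(\CCl)C(=O)OC | intermediate
6 | methyl (2Z)-2-(chloromethyl)-4-oxobut-2-enoate (CHO cis to CH2Cl) | O=C/C=C(\CCl)C(=O)OC | intermediate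
7 | furan-3-ylmethanol | OCc1ccoc1 | starting material
8 | lithium (2-lithiofuran-3-yl)methanolate (not isolated) | [Li]OCc1ccoc1[Li] | intermediate
9 | 3-(hydroxymethyl)furan-2-carbaldehyde | OCc1ccoc1C=O | intermediate
10 | 1-(triphenyl-λ5-phosphanylidene)propan-2-one | CC(=O)C=P(c1ccccc1)(c1ccccc1)c1ccccc1 | starting material
11 | (3E)-4-[3-(hydroxymethyl)furan-2-yl]but-3-en-2-one | CC(=O)/C=C/c1occc1CO | intermediate
12 | (E)-2-(trimethylsilyloxy)-4-{3-[(trimethylsilyloxy)methyl]furan-2-yl}buta-1,3-diene | C=C(O[Si](C)(C)C)/C=C/c1occc1CO[Si](C)(C)C | intermediate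
13 | methyl (2Z,4R,7E)-2-(chloromethyl)-6-oxo-4-(trichlorosilyloxy)-8-{3-[(trimethylsilyloxy)methyl]furan-2-yl}octa-2,7-dienoate (not isolated) | ClC/C(C(=O)OC)=C\[C@H](O[Si](Cl)(Cl)Cl)CC(=O)/C=C/c1occc1CO[Si](C)(C)C | intermediate
14 | methyl (2Z,4R,7E)-2-(chloromethyl)-4-hydroxy-8-[3-(hydroxymethyl)furan-2-yl]-6-oxoocta-2,7-dienoate | ClC/C(C(=O)OC)=C\[C@H](O)CC(=O)/C=C/c1occc1CO | intermediate
15 | methyl (2Z,4R,6S,7E)-2-(chloromethyl)-4,6-dihydroxy-8-[3-(hydroxymethyl)furan-2-yl]-6-methylocta-2,7-dienoate | ClC/C(C(=O)OC)=C\[C@H](O)C[C@@](O)(C)/C=C/c1occc1CO | intermediate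
16 | (2Z,4R,6S,7Z) isomer of 15 (not isolated) | ClC/C(C(=O)OC)=C\[C@H](O)C[C@@](O)(C)/C=C\c1occc1CO | intermediate
17 | methyl (2Z,4R)-2-(chloromethyl)-4-hydroxy-5-[(2S)-7-hydroxy-9-(hydroxymethyl)-2-methyl-1,6-dioxaspiro[4.4]nona-3,8-dien-2-yl]pent-2-enoate (epimers at spiro C5 and lactol C7) | ClC/C(C(=O)OC)=C\[C@H](O)C[C@@]1(C)C=CC2(O1)OC(O)C=C2CO | intermediate
18 | dichlorochromium(III) allyl derived from 17 (C13–Cr, alkene geometry fluxional, not isolated) | COC(=O)C(C[Cr](Cl)Cl)=C[C@H](O)C[C@@]1(C)C=CC2(O1)OC(O)C=C2CO | intermediate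
19 | methyl (3S,4Z,6R,7R,8R,10S)-3,10-epoxy-3,6,8,15-tetrahydroxygermacra-1,4,11(13)-trien-12-oate (formed as its Cr alkoxide, not isolated) | OC/C1=C/[C@@H](O)[C@H](C(=C)C(=O)OC)[C@H](O)C[C@@]2(C)C=C[C@]1(O)O2 | intermediate
20 | (3S,4Z,6R,7R,8R,10S)-3,10-epoxy-3,8,15-trihydroxygermacra-1,4,11(13)-trien-12,6-olide | OC/C1=C/[C@H]2OC(=O)C(=C)[C@@H]2[C@H](O)C[C@@]3(C)C=C[C@]1(O)O3 | intermediate
21 | angelic acid, (2Z)-2-methylbut-2-enoic acid | C/C=C(/C)C(=O)O | starting material
22 | angelic 2,4,6-trichlorobenzoic anhydride (not isolated) | C/C=C(/C)C(=O)OC(=O)c1c(Cl)cc(Cl)cc1Cl | intermediate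
23 | (3S,4Z,6R,7R,8R,10S)-8,15-bis(angeloyloxy)-3,10-epoxy-3-hydroxygermacra-1,4,11(13)-trien-12,6-olide (not isolated) | C/C=C(/C)C(=O)OC/C1=C/[C@H]2OC(=O)C(=C)[C@@H]2[C@H](OC(=O)/C(C)=C\C)C[C@@]3(C)C=C[C@]1(O)O3 | intermediate
24 | (5S,6S,7R,8R,10S)-8-angeloyloxy-5,10-epoxy-3-oxogermacra-1,4(15),11(13)-trien-12,6-olide (CNP0335602.1) | C=C1C(=O)O[C@H]2[C@H]1[C@H](OC(=O)/C(C)=C\C)C[C@@]1(C)C=CC(=O)C(=C)[C@@H]2O1 | target

**Total step count:** 10. **Longest linear sequence:** 8 (steps 3–10, from furan-3-ylmethanol).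

**Three steps most likely to fail**

**Step 9 (macrocyclisation on a protic spiro‑lactol).** Three things can go wrong. Ring opening of the lactol may be slow. Traces of the open enedione can be reduced by Cr(II). The face selectivity at C7 is not secured.
- The fallback replaces reductive metal insertion by redox‑neutral transmetalation. It sets out from 15 and comes back at 20.
- Pd(0)‑catalysed stannylation of the chloride with hexabutylditin gives the allylstannane triol F3.
- The same energy‑transfer isomerisation gives its 7Z isomer F4.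
- m‑CPBA/NaHCO3 oxidation of the furan gives the stannyl spiro‑lactol F5.
- InCl3 at high dilution then generates the allylindium dichloride with no reductant present. It closes C6–C7 through the same anti‑selective chair and lactonises to 20.

**Step 10 (double angeloylation and oxygen walk in one operation).**
- The hindered 8‑OH may acylate slowly.
- SN2 attack at C15 may compete with the desired SN2′ attack at C5.
- γ‑Deprotonation at C6 may also compete.

The fallback separates ring closure from acylation and uses a better leaving group. It sets out from 20 and comes back at 24.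
- NCS/Me2S converts only the primary allylic alcohol into the 15‑chloride F6.
- Cs2CO3 (or Ag2O) triggers the same SN2′ closure to the 8‑hydroxy ether F7.
- A single mixed‑anhydride angeloylation of the one remaining alcohol gives 24.

**Step 7 (chelate‑controlled methyl addition).** The dr may be modest, and enolisation or attack on the chloro‑acrylate are possible. The fallback gives up substrate control for ligand control on a protected substrate. It sets out from 14 and comes back at 15.
- TESCl/imidazole gives the bis(triethylsilyl) ether F1.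
- Me2Zn/Ti(OiPr)4 with a chiral bis(sulfonamide) diol ligand is non‑basic and inert to the ester and the chloride. It adds methyl to the ketone to give the tertiary alcohol F2.
- Buffered fluoride (TBAF/AcOH) removes both silyl groups and gives 15.

**Further compounds**
F1 | step 7 | methyl (2Z,4R,7E)-2-(chloromethyl)-6-oxo-4-(triethylsilyloxy)-8-{3-[(triethylsilyloxy)methyl]furan-2-yl}octa-2,7-dienoate | ClC/C(C(=O)OC)=C\[C@H](O[Si](CC)(CC)CC)CC(=O)/C=C/c1occc1CO[Si](CC)(CC)CC
F2 | step 7 | methyl (2Z,4R,6S,7E)-2-(chloromethyl)-6-hydroxy-6-methyl-4-(triethylsilyloxy)-8-{3-[(triethylsilyloxy)methyl]furan-2-yl}octa-2,7-dienoate | ClC/C(C(=O)OC)=C\[C@H](O[Si](CC)(CC)CC)C[C@@](O)(C)/C=C/c1occc1CO[Si](CC)(CC)CC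
F3 | step 9 | methyl (2Z,4R,6S,7E)-4,6-dihydroxy-8-[3-(hydroxymethyl)furan-2-yl]-6-methyl-2-[(tributylstannyl)methyl]octa-2,7-dienoate | CCCC[Sn](CCCC)(CCCC)C/C(C(=O)OC)=C\[C@H](O)C[C@@](O)(C)/C=C/c1occc1CO
F4 | step 9 | (2Z,4R,6S,7Z) isomer of F3 | CCCC[Sn](CCCC)(CCCC)C/C(C(=O)OC)=C\[C@H](O)C[C@@](O)(C)/C=C\c1occc1CO
F5 | step 9 | methyl (2Z,4R)-4-hydroxy-5-[(2S)-7-hydroxy-9-(hydroxymethyl)-2-methyl-1,6-dioxaspiro[4.4]nona-3,8-dien-2-yl]-2-[(tributylstannyl)methyl]pent-2-enoate | CCCC[Sn](CCCC)(CCCC)C/C(C(=O)OC)=C\[C@H](O)C[C@@]1(C)C=CC2(O1)OC(O)C=C2CO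
F6 | step 10 | (3S,4E,6R,7R,8R,10S)-15-chloro-3,10-epoxy-3,8-dihydroxygermacra-1,4,11(13)-trien-12,6-olide | ClC/C1=C/[C@H]2OC(=O)C(=C)[C@@H]2[C@H](O)C[C@@]3(C)C=C[C@]1(O)O3
F7 | step 10 | (5S,6S,7R,8R,10S)-5,10-epoxy-8-hydroxy-3-oxogermacra-1,4(15),11(13)-trien-12,6-olide | C=C1C(=O)O[C@H]2[C@H]1[C@H](O)C[C@@]1(C)C=CC(=O)C(=C)[C@@H]2O1
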